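A direct plan would buy all four benzene rings and join them: the triisopropylsilyl ether A1 of 3-chloro-5-methoxyphenol would be lithiated between OMe and Cl and added twice to ethyl formate to give the diarylcarbinol A2, which ionic hydrogenation would reduce to the dichlorodiarylmethane A3.
A twofold B-alkyl Suzuki coupling of A3 with the 9-BBN adduct A4 of silylated 4-vinylguaiacol would give the tetrasilyl ether A5, and fluoride would free the target.
Weakest would be the lithiation and double formate addition: an aryllithium ortho to chlorine can lose LiCl to an aryne on slight warming, the site of metalation rests only on the bulk of the silyl group, and the second addition must build a carbinol with four ortho substituents.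
Next would be the twofold sp3–sp2 coupling on the most advanced intermediate: both electron-rich, ortho-flanked C–Cl bonds must react, and mono-coupled, hydrodechlorinated and β-hydride-eliminated material would differ from A5 by one arm only and be hard to remove.
Third would be step economy: two silylations, the carbinol reduction and the fourfold desilylation, four of six steps, would add no skeletal bond.
No stereocentre and no ring closure would be at stake, since the target is achiral and every ring is bought.

Plan of the new route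
Each central ring is numbered C1 (bridge), C2 (OMe), C3 (H), C4 (OH), C5 (H), C6 (CH2CH2Ar). The retrosynthesis first returns the bridge CH2 to a diaryl ketone and then cuts C1–C2 and C5–C6 in both central rings at once.
This leaves a twofold-symmetric cross-conjugated diynone, ArCH2CH2–C≡C–CO–C≡C–CH2CH2Ar (C6≡C1–CO–C1'≡C6'), and two molecules of 1,1-dimethoxy-3-(trimethylsilyloxy)butadiene (C2–C5). The diynone comes from a zingerone-derived butyne and ethyl formate.
The enabling feature is that C2–C5 of each central ring carry a 1,3-dioxygen pattern with unsubstituted C3 and C5, the footprint of an acetoacetate-type diene. The only carbon substituents sit on the adjacent atoms C1 and C6, and the bridge carbon on C1 can be a carbonyl that polarizes both C1≡C6 triple bonds.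
Ring order: the two guaiacyl rings are bought (zingerone); the two central rings arise last and together, in one twofold Diels–Alder/aromatization.
No aryllithium next to a halogen, no aryl halide and no late cross-coupling occur. The OMe/OH placement is written into the diene (ketal carbon gives OMe, silyl enol ether carbon gives OH), and the single protecting group falls in the operation that reduces the ketone.

Key step: step 8

Remark: the target has no stereocentre, so no stereocontrol is needed; zingerone, 4-methoxybenzyl chloride, 1,1-dichloroethene and acetyl chloride are taken as the commercial starting materials.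

Step 1
Reactants: 1 zingerone, 4-(4-hydroxy-3-methoxyphenyl)butan-2-one; 2 4-methoxybenzyl chloride
Product: 3 4-{3-methoxy-4-[(4-methoxybenzyl)oxy]phenyl}butan-2-one
Conditions: K2CO3 (1.5 equiv), DMF, 60 °C
Reagents that add atoms: none
Why: Williamson ether synthesis, in which K2CO3 forms only the phenoxide and the activated benzylic chloride alkylates it; the 4-methoxybenzyl group is chosen because it should survive amide bases, Grignard reagents, MnO2 and heat and leave in the final acidic reduction.

Step 2
Reactants: 3 4-{3-methoxy-4-[(4-methoxybenzyl)oxy]phenyl}butan-2-one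
Product: 6 4-(but-3-yn-1-yl)-2-methoxy-1-[(4-methoxybenzyl)oxy]benzene, via diethyl enol phosphate 4 (not isolated), via lithium acetylide 5 (not isolated)
Conditions: LiN(i-Pr)2 (1.05 equiv), THF, −78 °C; ClP(O)(OEt)2 (1.1 equiv), −78 °C → rt; then LiN(i-Pr)2 (2.3 equiv), THF, −78 °C → rt; H2O
Reagents that add atoms: none
Why: Negishi conversion of a methyl ketone into a terminal alkyne, in which kinetic deprotonation at CH3 and O-phosphorylation give the 1-en-2-yl phosphate, and β-elimination with excess amide base is driven to the acetylide, which water protonates.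

Step 3
Reactants: 6 4-(but-3-yn-1-yl)-2-methoxy-1-[(4-methoxybenzyl)oxy]benzene (2.1 equiv per formate)
Product: 9 1,9-bis{3-methoxy-4-[(4-methoxybenzyl)oxy]phenyl}nona-3,6-diyn-5-ol, via alkynylmagnesium bromide 7 (not isolated), via alkynal 8 (not isolated)
Conditions: EtMgBr (2.05 equiv), THF, 0 → 40 °C; HCO2Et (1.0 equiv), 0 °C → rt; H2O
Reagents that add atoms: ethyl formate, CCOC=O
Why: EtMgBr deprotonates the isolated terminal alkyne to the alkynyl Grignard reagent, and its twofold addition to a formate ester (addition–elimination to the alkynal, then 1,2-addition) gives the symmetric bis-propargylic carbinol, whose carbinol carbon bears two identical groups and is not a stereocentre.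

Step 4
Reactants: 9 1,9-bis{3-methoxy-4-[(4-methoxybenzyl)oxy]phenyl}nona-3,6-diyn-5-ol
Product: 10 1,9-bis{3-methoxy-4-[(4-methoxybenzyl)oxy]phenyl}nona-3,6-diyn-5-one
Conditions: MnO2 (activated, 15 equiv), CH2Cl2, rt
Reagents that add atoms: none
Why: MnO2 oxidation of a doubly propargylic (activated) alcohol runs under neutral, non-nucleophilic conditions, so the electrophilic diynone is not exposed to reagents that add to it, and the benzylic ethers are untouched.

Step 5
Reactants: 11 1,1-dichloroethene; 12 acetyl chloride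
Product: 14 4,4-dichlorobut-3-en-2-one, via 4,4,4-trichlorobutan-2-one 13 (not isolated)
Conditions: AlCl3 (1.05 equiv), CH2Cl2, 0 °C → rt; ice-water; distillation (loss of HCl)
Reagents that add atoms: none
Why: Friedel–Crafts (Kondakov) acylation of the alkene at its CH2 terminus, chloride capture at the CCl2 cation and β-elimination of HCl give the β,β-dichlorovinyl ketone.

Step 6
Reactants: 14 4,4-dichlorobut-3-en-2-one
Product: 15 4,4-dimethoxybut-3-en-2-one
Conditions: NaOMe (2.1 equiv), MeOH, 0 °C → rt
Reagents that add atoms: sodium methoxide, C[O-].[Na+]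
Why: Twofold vinylic nucleophilic substitution (conjugate addition–elimination) at the β-carbon of the enone gives the push–pull ketene acetal, which two donor oxygens deactivate against a third addition.

Step 7
Reactants: 15 4,4-dimethoxybut-3-en-2-one
Product: 16 1,1-dimethoxy-3-(trimethylsilyloxy)buta-1,3-diene
Conditions: LiN(i-Pr)2 (1.1 equiv), THF, −78 °C; Me3SiCl (1.2 equiv), −78 °C → rt; distilled, used at once
Reagents that add atoms: chlorotrimethylsilane, C[Si](C)(C)Cl
Why: The methyl group is the only enolisable position, and O-silylation of its lithium enolate gives the Brassard-type 1,1-dialkoxy-3-silyloxydiene.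

Step 8
Reactants: 10 1,9-bis{3-methoxy-4-[(4-methoxybenzyl)oxy]phenyl}nona-3,6-diyn-5-one; 16 1,1-dimethoxy-3-(trimethylsilyloxy)buta-1,3-diene (3 equiv)
Product: 18 bis[4-hydroxy-2-methoxy-6-(2-{3-methoxy-4-[(4-methoxybenzyl)oxy]phenyl}ethyl)phenyl]methanone, via twofold cyclohexa-1,4-diene ketal cycloadduct 17 (not isolated)
Conditions: toluene, 110 °C, sealed tube, N2; then 0.5 M HCl, THF, 0 °C → rt
Reagents that add atoms: none
Why: The electron-rich diene 16, whose HOMO coefficient is largest at the CH2 terminus C4 (pushed by the silyloxy and both ketal oxygens), adds to each electron-poor triple bond of 10, whose LUMO coefficient is largest at the carbon β to the carbonyl, in a normal-demand [4+2] cycloaddition that is concerted or passes through a Mukaiyama–Michael zwitterion closing to the same ring. The closest known reaction is the Danishefsky–Brassard Diels–Alder/aromatization of 1,1-dialkoxy-3-silyloxybutadienes with 2-alkynoates and alkynyl ketones, which gives 6-alkyl-4-hydroxy-2-methoxyaryl carbonyl compounds. Each central benzene ring is closed by two bonds formed in one event, diene C4 to the alkyne carbon bearing the arylethyl chain and the ketal carbon C1 to the alkyne carbon bearing the carbonyl, and the cyclohexa-1,4-diene ketal 17 then aromatizes on mild acid by loss of methanol and of the silyl group; no stereocentre is formed. The step needs regioselectivity, secured by this matched polarization, so that OMe ends ortho and OH para to the bridge carbon with the chain on the other ortho carbon. It also needs both ynone units to react, which the carbonyl secures because it stays conjugated to the second triple bond after the first ring has formed, while the new aryl ring, twisted out of the carbonyl plane by its two ortho substituents, does not quench that activation. Chemoselectivity for C≡C over C=O follows from the absence of a Lewis acid, and since the diene delivers OMe from its ketal carbon and OH from its silyl enol ether carbon, no selective methylation is needed.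

Step 9
Reactants: 18 bis[4-hydroxy-2-methoxy-6-(2-{3-methoxy-4-[(4-methoxybenzyl)oxy]phenyl}ethyl)phenyl]methanone
Product: 21 4,4'-methylenebis{5-[2-(4-hydroxy-3-methoxyphenyl)ethyl]-3-methoxyphenol}, via tetraphenol ketone 19 (not isolated), via diarylmethanol 20 (not isolated)
Conditions: Et3SiH (8 equiv), CF3CO2H/CH2Cl2 (1:4), 0 °C → rt, N2
Reagents that add atoms: none
Why: Kursanov–Parnes ionic hydrogenation, in which the ketone protonated in CF3CO2H takes hydride from the silane and the resulting carbinol ionises to a diarylmethyl cation stabilised by the para-OH and ortho-OMe groups and takes a second hydride, while the same medium cleaves both 4-methoxybenzyl ethers and the silane traps their cation as 4-methylanisole.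

Compound list
1 | zingerone, 4-(4-hydroxy-3-methoxyphenyl)butan-2-one | CC(=O)CCc1ccc(O)c(OC)c1 | starting material
2 | 4-methoxybenzyl chloride | COc1ccc(CCl)cc1 | starting material
3 | 4-{3-methoxy-4-[(4-methoxybenzyl)oxy]phenyl}butan-2-one | CC(=O)CCc1ccc(OCc2ccc(OC)cc2)c(OC)c1 | intermediate
4 | diethyl 4-{3-methoxy-4-[(4-methoxybenzyl)oxy]phenyl}but-1-en-2-yl phosphate | C=C(CCc1ccc(OCc2ccc(OC)cc2)c(OC)c1)OP(=O)(OCC)OCC | intermediate
5 | (4-{3-methoxy-4-[(4-methoxybenzyl)oxy]phenyl}but-1-yn-1-yl)lithium | [Li]C#CCCc1ccc(OCc2ccc(OC)cc2)c(OC)c1 | intermediate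
6 | 4-(but-3-yn-1-yl)-2-methoxy-1-[(4-methoxybenzyl)oxy]benzene | C#CCCc1ccc(OCc2ccc(OC)cc2)c(OC)c1 | intermediate
7 | bromo(4-{3-methoxy-4-[(4-methoxybenzyl)oxy]phenyl}but-1-yn-1-yl)magnesium | Br[Mg]C#CCCc1ccc(OCc2ccc(OC)cc2)c(OC)c1 | intermediate
8 | 5-{3-methoxy-4-[(4-methoxybenzyl)oxy]phenyl}pent-2-ynal | O=CC#CCCc1ccc(OCc2ccc(OC)cc2)c(OC)c1 | intermediate
9 | 1,9-bis{3-methoxy-4-[(4-methoxybenzyl)oxy]phenyl}nona-3,6-diyn-5-ol | OC(C#CCCc1ccc(OCc2ccc(OC)cc2)c(OC)c1)C#CCCc1ccc(OCc2ccc(OC)cc2)c(OC)c1 | intermediate
10 | 1,9-bis{3-methoxy-4-[(4-methoxybenzyl)oxy]phenyl}nona-3,6-diyn-5-one | O=C(C#CCCc1ccc(OCc2ccc(OC)cc2)c(OC)c1)C#CCCc1ccc(OCc2ccc(OC)cc2)c(OC)c1 | intermediate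
11 | 1,1-dichloroethene | C=C(Cl)Cl | starting material
12 | acetyl chloride | CC(=O)Cl | starting material
13 | 4,4,4-trichlorobutan-2-one | CC(=O)CC(Cl)(Cl)Cl | intermediate
14 | 4,4-dichlorobut-3-en-2-one | CC(=O)C=C(Cl)Cl | intermediate
15 | 4,4-dimethoxybut-3-en-2-one | CC(=O)C=C(OC)OC | intermediate
16 | 1,1-dimethoxy-3-(trimethylsilyloxy)buta-1,3-diene | C=C(O[Si](C)(C)C)C=C(OC)OC | intermediate
17 | bis[6,6-dimethoxy-2-(2-{3-methoxy-4-[(4-methoxybenzyl)oxy]phenyl}ethyl)-4-(trimethylsilyloxy)cyclohexa-1,4-dien-1-yl]methanone | O=C(C1=C(CCc2ccc(OCc3ccc(OC)cc3)c(OC)c2)CC(O[Si](C)(C)C)=CC1(OC)OC)C1=C(CCc2ccc(OCc3ccc(OC)cc3)c(OC)c2)CC(O[Si](C)(C)C)=CC1(OC)OC | intermediate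
18 | bis[4-hydroxy-2-methoxy-6-(2-{3-methoxy-4-[(4-methoxybenzyl)oxy]phenyl}ethyl)phenyl]methanone | O=C(c1c(CCc2ccc(OCc3ccc(OC)cc3)c(OC)c2)cc(O)cc1OC)c1c(CCc2ccc(OCc3ccc(OC)cc3)c(OC)c2)cc(O)cc1OC | intermediate
19 | bis{4-hydroxy-2-[2-(4-hydroxy-3-methoxyphenyl)ethyl]-6-methoxyphenyl}methanone | O=C(c1c(CCc2ccc(O)c(OC)c2)cc(O)cc1OC)c1c(CCc2ccc(O)c(OC)c2)cc(O)cc1OC | intermediate
20 | bis{4-hydroxy-2-[2-(4-hydroxy-3-methoxyphenyl)ethyl]-6-methoxyphenyl}methanol | OC(c1c(CCc2ccc(O)c(OC)c2)cc(O)cc1OC)c1c(CCc2ccc(O)c(OC)c2)cc(O)cc1OC | intermediate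
21 | 4,4'-methylenebis{5-[2-(4-hydroxy-3-methoxyphenyl)ethyl]-3-methoxyphenol} (achiral) | COc1cc(CCc2cc(O)cc(OC)c2Cc2c(CCc3ccc(O)c(OC)c3)cc(O)cc2OC)ccc1O | target

Total step count: 9. Longest linear sequence: 6 (steps 1, 2, 3, 4, 8, 9); the diene branch (steps 5–7) joins at step 8.

Steps most likely to fail

Step 8. The doubly activated diynone may be consumed by uncontrolled conjugate addition and oligomerization with the nucleophilic diene before both rings close, or the second cycloaddition may stall at the stage of the mono-aryl ynone so that prolonged heating destroys the diene. The fallback builds the central rings one at a time; it sets out from alkyne 6 and comes back to the route at target 21. Deprotonation of 6 with EtMgBr (THF, 0 → 40 °C) gives the Grignard reagent 7, and formylation with DMF followed by a cold aqueous KH2PO4 quench would give the alkynal 8, this time isolated. Cycloaddition of 8 with diene 16 (toluene, 80–110 °C; dilute HCl) should give 4-hydroxy-2-methoxy-6-(2-{3-methoxy-4-[(4-methoxybenzyl)oxy]phenyl}ethyl)benzaldehyde F1. Alkylation with chloride 2 (K2CO3, DMF) would give 2-methoxy-4-[(4-methoxybenzyl)oxy]-6-(2-{3-methoxy-4-[(4-methoxybenzyl)oxy]phenyl}ethyl)benzaldehyde F2. Addition of the Grignard reagent 7, made again from 6 and EtMgBr, would give the racemic 1-aryl-5-arylpent-2-yn-1-ol F3, and MnO2 the corresponding aryl alkynyl ketone, 1-aryl-5-arylpent-2-yn-1-one F4. This purified single dienophile can be heated with fresh 16 under more forcing conditions (xylene, 140 °C; dilute HCl) to give the unsymmetrically protected benzophenone, the mono(4-methoxybenzyl) ether of 18 at one central phenol F5. Under the conditions of step 9, F5 would lose all three 4-methoxybenzyl groups and be reduced to 21.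

Step 9. In strong acid the electron-rich diarylmethane may be protonated at the bridge-bearing carbon and fragment (retro-Friedel–Crafts). The 4-methoxybenzyl cation may also alkylate the resorcinol rings, or reduction may stall at the hindered carbonyl. The fallback avoids protic acid; it sets out from 18 and comes back at 21. NaBH4 in aqueous NaOH/EtOH at reflux reduces para-hydroxyaryl ketones to methylene compounds by way of the phenoxide carbinol and a para-quinone methide. It should give bis[4-hydroxy-2-methoxy-6-(2-{3-methoxy-4-[(4-methoxybenzyl)oxy]phenyl}ethyl)phenyl]methane F6. Neutral hydrogenolysis (H2, Pd/C, EtOAc/MeOH) would then remove both benzylic ethers and give 21.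

Step 2. Enolization may occur partly toward the methylene side, and the terminal alkyne may isomerize to the allene during the elimination. The fallback makes the alkyne by one-carbon homologation of an aldehyde; it sets out from chloride 2 and comes back at alkyne 6. Commercial 3-(4-hydroxy-3-methoxyphenyl)propan-1-ol F7 (dihydroconiferyl alcohol) would be alkylated at the phenol only (2, K2CO3, DMF) to give 3-{3-methoxy-4-[(4-methoxybenzyl)oxy]phenyl}propan-1-ol F8. Oxidation (Dess–Martin periodinane, CH2Cl2) would give 3-{3-methoxy-4-[(4-methoxybenzyl)oxy]phenyl}propanal F9. Seyferth–Gilbert homologation with the Ohira–Bestmann reagent (dimethyl (1-diazo-2-oxopropyl)phosphonate, K2CO3, MeOH) would give 6.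

Further compounds
F1 | step 8 | 4-hydroxy-2-methoxy-6-(2-{3-methoxy-4-[(4-methoxybenzyl)oxy]phenyl}ethyl)benzaldehyde | O=Cc1c(CCc2ccc(OCc3ccc(OC)cc3)c(OC)c2)cc(O)cc1OC
F2 | step 8 | 2-methoxy-4-[(4-methoxybenzyl)oxy]-6-(2-{3-methoxy-4-[(4-methoxybenzyl)oxy]phenyl}ethyl)benzaldehyde | O=Cc1c(CCc2ccc(OCc3ccc(OC)cc3)c(OC)c2)cc(OCc2ccc(OC)cc2)cc1OC
F3 | step 8 | 1-[2-methoxy-4-[(4-methoxybenzyl)oxy]-6-(2-{3-methoxy-4-[(4-methoxybenzyl)oxy]phenyl}ethyl)phenyl]-5-{3-methoxy-4-[(4-methoxybenzyl)oxy]phenyl}pent-2-yn-1-ol (racemic) | OC(C#CCCc1ccc(OCc2ccc(OC)cc2)c(OC)c1)c1c(CCc2ccc(OCc3ccc(OC)cc3)c(OC)c2)cc(OCc2ccc(OC)cc2)cc1OC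
F4 | step 8 | 1-[2-methoxy-4-[(4-methoxybenzyl)oxy]-6-(2-{3-methoxy-4-[(4-methoxybenzyl)oxy]phenyl}ethyl)phenyl]-5-{3-methoxy-4-[(4-methoxybenzyl)oxy]phenyl}pent-2-yn-1-one | O=C(C#CCCc1ccc(OCc2ccc(OC)cc2)c(OC)c1)c1c(CCc2ccc(OCc3ccc(OC)cc3)c(OC)c2)cc(OCc2ccc(OC)cc2)cc1OC
F5 | step 8 | [4-hydroxy-2-methoxy-6-(2-{3-methoxy-4-[(4-methoxybenzyl)oxy]phenyl}ethyl)phenyl][2-methoxy-4-[(4-methoxybenzyl)oxy]-6-(2-{3-methoxy-4-[(4-methoxybenzyl)oxy]phenyl}ethyl)phenyl]methanone | O=C(c1c(CCc2ccc(OCc3ccc(OC)cc3)c(OC)c2)cc(O)cc1OC)c1c(CCc2ccc(OCc3ccc(OC)cc3)c(OC)c2)cc(OCc2ccc(OC)cc2)cc1OC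
F6 | step 9 | bis[4-hydroxy-2-methoxy-6-(2-{3-methoxy-4-[(4-methoxybenzyl)oxy]phenyl}ethyl)phenyl]methane | C(c1c(CCc2ccc(OCc3ccc(OC)cc3)c(OC)c2)cc(O)cc1OC)c1c(CCc2ccc(OCc3ccc(OC)cc3)c(OC)c2)cc(O)cc1OC
F7 | step 2 | 3-(4-hydroxy-3-methoxyphenyl)propan-1-ol | OCCCc1ccc(O)c(OC)c1
F8 | step 2 | 3-{3-methoxy-4-[(4-methoxybenzyl)oxy]phenyl}propan-1-ol | OCCCc1ccc(OCc2ccc(OC)cc2)c(OC)c1
F9 | step 2 | 3-{3-methoxy-4-[(4-methoxybenzyl)oxy]phenyl}propanal | O=CCCc1ccc(OCc2ccc(OC)cc2)c(OC)c1
A1 | direct plan | (3-chloro-5-methoxyphenoxy)triisopropylsilane | COc1cc(Cl)cc(O[Si](C(C)C)(C(C)C)C(C)C)c1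
A2 | direct plan | bis[2-chloro-6-methoxy-4-(triisopropylsilyloxy)phenyl]methanol | OC(c1c(Cl)cc(O[Si](C(C)C)(C(C)C)C(C)C)cc1OC)c1c(Cl)cc(O[Si](C(C)C)(C(C)C)C(C)C)cc1OC
A3 | direct plan | bis[2-chloro-6-methoxy-4-(triisopropylsilyloxy)phenyl]methane | COc1cc(O[Si](C(C)C)(C(C)C)C(C)C)cc(Cl)c1Cc1c(Cl)cc(O[Si](C(C)C)(C(C)C)C(C)C)cc1OC
A4 | direct plan | 9-{2-[3-methoxy-4-(triisopropylsilyloxy)phenyl]ethyl}-9-borabicyclo[3.3.1]nonane | COc1cc(CCB2C3CCCC2CCC3)ccc1O[Si](C(C)C)(C(C)C)C(C)C
A5 | direct plan | bis{2-methoxy-6-[2-(3-methoxy-4-triisopropylsilyloxyphenyl)ethyl]-4-(triisopropylsilyloxy)phenyl}methane | COc1cc(CCc2cc(O[Si](C(C)C)(C(C)C)C(C)C)cc(OC)c2Cc2c(CCc3ccc(O[Si](C(C)C)(C(C)C)C(C)C)c(OC)c3)cc(O[Si](C(C)C)(C(C)C)C(C)C)cc2OC)ccc1O[Si](C(C)C)(C(C)C)C(C)C
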